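Leftover solid substrate reads 0% at 15.0 h in the south-east run, yet product reads 0.1% there, so what dissolved stands in this flask as something other than solid or product.

south-east run (percent of the solid substrate charged)

| time / h | product / % | solid substrate / % |
|---|---|---|
| 3.00 | 0.2 | 57.1 |
| 4.00 | 0 | 49.8 |
| 6.00 | 0.3 | 36.7 |
| 10.0 | 0 | 12.8 |
| 15.0 | 0.1 | 0 |
| 25.0 | 0.8 | 0 |
| 40.0 | 3.2 | 0.4 |

(readings scatter by 0.3 percentage points)

- south-east: solid substrate 1.5 M; the very flask that is asked about, followed so far
- flask: solid substrate 1.5 M; time 3.0 d

- amount of product at 3.0 d, in percent of the solid substrate charged
- the change that raises the amount of product at 3.0 d, in percent of the solid substrate charged most ("none" if none brings more than 2 percentage points) (zeta / delta / none)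
- amount of product at 3.0 d, in percent of the solid substrate charged, after zeta

- zeta: doubling the solubility of the solid substrate, all else as stated
- delta: doubling the dissolution coefficient of the solid substrate, all else as stated

Two of us read the last two product readings of this run differently. The first treats the flask as lags in series, whose output climbs early on as a power of time. The readings at 25.0 h and 40.0 h give the exponent 2.95, and that curve reaches 18.1% at 3.0 d.

I hold the second view: once the stages have filled, product arrives at a steady pace. The slope between those readings is 0.00160 h⁻¹, and this is what I carry: the ramp rate, the fraction of the charge arriving as product per hour. It is a reading, and each end scatters by 0.3 percentage points. Continued from 40.0 h, the ramp gives 8.32% at 3.0 d.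

Solid substrate reads 49.8% at 4.00 h, so the middle of the feed lies near that time. If a change pulled that middle right back to the start, the ramp would move earlier by that time and gain 0.64 points, less than 2 points. I therefore commit to none as the best change, and to 8.96% after zeta.

The forecast, on the side of the rising curve, gives 14% (range 8% to 24%), “though this is uncertain”, with none as the best change and 15.5% after zeta.

The flask gives 10.1%, and 10.8% after zeta; zeta adds 0.72 points and delta 0.31 points, so the best change is none.

    starting material → intermediate A (k = 0.155 h⁻¹)
    intermediate A → intermediate B (k = 0.00586 h⁻¹)
    intermediate B → intermediate C (k = 0.0572 h⁻¹)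
    intermediate C → product (k = 0.0780 h⁻¹)
    solid substrate ⇌ starting material, rate k5*(cs5 - [starting material]) while solid is left; crystals form when [starting material] > cs5 (solubility = 0.720 M, k = 0.543 h⁻¹)
    intermediate B → decomposed reagent (k = 0.0585 h⁻¹)

This flask lands 1.8 points above my ramp and 8 points below the power curve, so nearer the ramp. At 3.00 d intermediate A, the resting state, still holds 70.1%. The power curve keeps the early hours. Take the neighbouring flask, the same flask read at 20 h. Walking the ramp back from 40.0 h removes 3.20%, equal to the reading 3.2%, so the ramp stands at zero there. The power curve gives 0.414%, and the neighbouring flask holds 0.385% product.

Readings and results are calculated from invented constants.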